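**Retrosynthetic overview**
1. Brevipolide I ⇒ diol 17 + (Z)-4-methoxycinnamic acid 19 (site-selective C6'-O acylation, last step).
2. Cyclopropane (second ring, formed last): the C2'–C4' bond comes from 3-exo-tet attack of the C4' ketone enolate on C2'–O of cyclic sulfate 15, a stand-in for the biosynthetic cis-1',2'-epoxide; this sets C2' and C4' and frees C1'–OH.
3. 15 ⇒ (Z)-olefin 12 (substrate-controlled syn-dihydroxylation sets C1'/C2') ⇒ alkynyl lactone 11 (Lindlar).
4. Dihydropyranone (first ring): polyketide-style C2 + C2 extension of ynal 6 (acetaldehyde aldol sets C6, then Z-olefination) and lactonisation of the (Z)-5-hydroxy-2-enoate.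
5. 6 ⇒ lactate-derived vinyl ketone 3 + propiolaldehyde acetal 4 (conjugate alkynylation makes C2'–C3'); C6' comes from (S)-lactamide 1.

Assumption (biosynthesis): the cyclopropane is taken to arise by attack of the C4' enolate of the C5' ketone on C2' of a cis-1',2'-epoxide of a 6-[(Z)-heptenyl]pyranone, and the lactone by lactonisation of a polyketide (Z)-5-hydroxy-2-enoyl chain.
Assumption (supply): (S)-N,N-dimethyllactamide 1 is bought; otherwise it is one extra step from ethyl (S)-lactate and Me2NH.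
Numbering: ring C2–C6; side chain C1' (carbinol), C2'/C3'/C4' (cyclopropane, C3' = CH2), C5' (C=O), C6' (acyloxy carbon), C7' (CH3).

**Step 1**
Reactants: 1 (S)-2-hydroxy-N,N-dimethylpropanamide
Product: 2 (S)-2-[(tert-butyldimethylsilyl)oxy]-N,N-dimethylpropanamide
Conditions: TBSCl, imidazole, DMF, rt
Reagents that add atoms: tert-butyldimethylsilyl chloride, CC(C)(C)[Si](C)(C)Cl
Why: Imidazole-promoted silylation (Corey TBS protection) of the only hydroxyl; the lactate stereocentre (future C6', S) is not involved.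

**Step 2**
Reactants: 2 (S)-2-[(tert-butyldimethylsilyl)oxy]-N,N-dimethylpropanamide
Product: 3 (S)-4-[(tert-butyldimethylsilyl)oxy]pent-1-en-3-one
Conditions: CH2=CHMgBr, THF, −20 → 0 °C; inverse quench into cold 1 M HCl
Reagents that add atoms: vinylmagnesium bromide, C=C[Mg]Br
Why: Grignard acylation of a tertiary amide stops at the tetrahedral magnesium hemiaminal (no over-addition), and the inverse acid quench protonates Me2NH before it can add to the enone; C6' is untouched.

**Step 3**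
Reactants: 3 (S)-4-[(tert-butyldimethylsilyl)oxy]pent-1-en-3-one; 4 3,3-diethoxyprop-1-yne
Product: 6 (S)-7-[(tert-butyldimethylsilyl)oxy]-6-oxooct-2-ynal, via alkynyl diethyl acetal 5 (not isolated)
Conditions: 4 (2 equiv), Pd(OAc)2 (5 mol %), PMe3 (20 mol %), acetone, 60 °C; then Amberlyst-15, acetone–H2O, rt
Reagents that add atoms: water, O
Why: Pd(II)/phosphine-catalysed 1,4-addition (conjugate hydroalkynylation) of a terminal alkyne to an alkyl vinyl ketone forms C2'–C3' under neutral conditions that spare the ketone and its α-stereocentre, and acid hydrolysis then unmasks the ynal.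

**Step 4**
Reactants: 6 (S)-7-[(tert-butyldimethylsilyl)oxy]-6-oxooct-2-ynal; 7 acetaldehyde; 8 ethyl 2-[bis(2-methylphenoxy)phosphoryl]acetate
Product: 11 (R)-6-[(S)-6-[(tert-butyldimethylsilyl)oxy]-5-oxohept-1-yn-1-yl]-5,6-dihydro-2H-pyran-2-one, via aldol adduct 9 (not isolated), via Z-hydroxy-enoate 10 (not isolated)
Conditions: MeCHO (5 equiv), (S)-α,α-bis[3,5-bis(trifluoromethyl)phenyl]prolinol (10 mol %), DMF, 4 °C; evaporate MeCHO; 8, NaH, THF, −78 → 0 °C; 1 M HCl quench; TsOH (cat.), CH2Cl2, rt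
Reagents that add atoms: none
Why: The diarylprolinol-catalysed enamine cross-aldol of acetaldehyde attacks the Re face of the ynal in the H-bonded proline-type transition state and sets C6 as R, an Ando Z-selective Horner–Wadsworth–Emmons olefination adds the next C2 unit, and the (Z)-5-hydroxy-2-enoate lactonises under acid in the way a polyketide chain is released.

**Step 5**
Reactants: 11 (R)-6-[(S)-6-[(tert-butyldimethylsilyl)oxy]-5-oxohept-1-yn-1-yl]-5,6-dihydro-2H-pyran-2-one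
Product: 12 (R)-6-[(S,Z)-6-[(tert-butyldimethylsilyl)oxy]-5-oxohept-1-en-1-yl]-5,6-dihydro-2H-pyran-2-one
Conditions: H2 (1 atm), Lindlar catalyst, quinoline, EtOAc, rt
Reagents that add atoms: none
Why: Lindlar semihydrogenation adds H2 syn to the internal alkyne and gives the Z-olefin; the conjugated lactone olefin, the ketone and both stereocentres are untouched.

**Step 6**
Reactants: 12 (R)-6-[(S,Z)-6-[(tert-butyldimethylsilyl)oxy]-5-oxohept-1-en-1-yl]-5,6-dihydro-2H-pyran-2-one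
Product: 13 (R)-6-[(1S,2S,6S)-6-[(tert-butyldimethylsilyl)oxy]-1,2-dihydroxy-5-oxoheptyl]-5,6-dihydro-2H-pyran-2-one
Conditions: OsO4 (2 mol %), NMO, acetone–H2O, 0 °C; minor diastereomer removed by chromatography
Reagents that add atoms: N-methylmorpholine N-oxide, C[N+]1([O-])CCOCC1; water, O
Why: Upjohn dihydroxylation adds both oxygens syn to the Z-olefin (erythro 1',2'-diol) on the face anti to the allylic C6–O bond in the A(1,3)-minimised conformer (Kishi's empirical rule), which sets C1' and C2' as S,S; the electron-poor lactone olefin reacts far more slowly.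

**Step 7**
Reactants: 13 (R)-6-[(1S,2S,6S)-6-[(tert-butyldimethylsilyl)oxy]-1,2-dihydroxy-5-oxoheptyl]-5,6-dihydro-2H-pyran-2-one
Product: 15 (R)-6-[(4R,5S)-5-[(S)-4-[(tert-butyldimethylsilyl)oxy]-3-oxopentyl]-2,2-dioxido-1,3,2-dioxathiolan-4-yl]-5,6-dihydro-2H-pyran-2-one, via cyclic sulfite 14 (not isolated)
Conditions: SOCl2, Et3N, CH2Cl2, 0 °C; then RuCl3·xH2O (0.5 mol %), NaIO4, MeCN–H2O, 0 °C
Reagents that add atoms: thionyl chloride, O=S(Cl)Cl; sodium periodate, [Na+].[O-]I(=O)(=O)=O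
Why: Sharpless cyclic sulfate synthesis (cyclic sulfite, then RuO4 oxidation at sulfur) turns the cis-diol into an epoxide-like electrophile with both C–O configurations retained (C1' becomes R only because of the CIP priority change); low Ru loading at 0 °C spares the enoate.

**Step 8**
Reactants: 15 (R)-6-[(4R,5S)-5-[(S)-4-[(tert-butyldimethylsilyl)oxy]-3-oxopentyl]-2,2-dioxido-1,3,2-dioxathiolan-4-yl]-5,6-dihydro-2H-pyran-2-one
Product: 17 (R)-6-[(S)-hydroxy{(1S,2S)-2-[(S)-2-hydroxypropanoyl]cyclopropyl}methyl]-5,6-dihydro-2H-pyran-2-one, via cyclopropyl sulfate lithium salt 16 (not isolated)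
Conditions: LiHMDS (1.1 equiv), THF, −78 → 0 °C; then HCl/MeOH (1.25 M), 0 °C → rt
Reagents that add atoms: none
Why: Kinetic deprotonation on the CH2 side of the ketone gives the C4' enolate, which opens the cyclic sulfate at C2' by a 3-exo-tet SN2 enolate alkylation (inversion at C2', trans ring closure sets C4', C1'–O kept as the sulfate monoester, the laboratory counterpart of the presumed enolate/cis-epoxide opening), and acidic methanolysis then removes the sulfate by S–O cleavage together with the TBS ether.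

**Step 9**
Reactants: 18 3-(4-methoxyphenyl)prop-2-ynoic acid
Product: 19 (Z)-3-(4-methoxyphenyl)prop-2-enoic acid
Conditions: H2 (1 atm), Lindlar catalyst, quinoline, EtOAc, rt
Reagents that add atoms: none
Why: Lindlar semihydrogenation (syn addition of H2) of the arylpropiolic acid gives the Z-cinnamic acid.

**Step 10**
Reactants: 17 (R)-6-[(S)-hydroxy{(1S,2S)-2-[(S)-2-hydroxypropanoyl]cyclopropyl}methyl]-5,6-dihydro-2H-pyran-2-one; 19 (Z)-3-(4-methoxyphenyl)prop-2-enoic acid
Product: 20 brevipolide I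
Conditions: EDC·HCl, DMAP (cat.), CH2Cl2, −20 → 0 °C, dark
Reagents that add atoms: none
Why: Steglich esterification should take place at the less hindered C6' methyl carbinol and not at C1'–OH, which is flanked by two branched carbons; no stereocentre is touched and the Z-olefin is kept by working cold and in the dark.

**Compound list**
1 | (S)-2-hydroxy-N,N-dimethylpropanamide | C[C@H](O)C(=O)N(C)C | starting material
2 | (S)-2-[(tert-butyldimethylsilyl)oxy]-N,N-dimethylpropanamide | C[C@H](O[Si](C)(C)C(C)(C)C)C(=O)N(C)C | intermediate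
3 | (S)-4-[(tert-butyldimethylsilyl)oxy]pent-1-en-3-one | C[C@H](O[Si](C)(C)C(C)(C)C)C(=O)C=C | intermediate
4 | 3,3-diethoxyprop-1-yne | C#CC(OCC)OCC | starting material
5 | (S)-2-[(tert-butyldimethylsilyl)oxy]-8,8-diethoxyoct-6-yn-3-one | C[C@H](O[Si](C)(C)C(C)(C)C)C(=O)CCC#CC(OCC)OCC | intermediate
6 | (S)-7-[(tert-butyldimethylsilyl)oxy]-6-oxooct-2-ynal | C[C@H](O[Si](C)(C)C(C)(C)C)C(=O)CCC#CC=O | intermediate
7 | acetaldehyde | CC=O | starting material
8 | ethyl 2-[bis(2-methylphenoxy)phosphoryl]acetate | CCOC(=O)CP(=O)(Oc1ccccc1C)Oc1ccccc1C | starting material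
9 | (3R,9S)-9-[(tert-butyldimethylsilyl)oxy]-3-hydroxy-8-oxodec-4-ynal | O=CC[C@@H](O)C#CCCC(=O)[C@H](C)O[Si](C)(C)C(C)(C)C | intermediate
10 | ethyl (2Z,5R,11S)-11-[(tert-butyldimethylsilyl)oxy]-5-hydroxy-10-oxododec-2-en-6-ynoate | CCOC(=O)/C=C\C[C@@H](O)C#CCCC(=O)[C@H](C)O[Si](C)(C)C(C)(C)C | intermediate
11 | (R)-6-[(S)-6-[(tert-butyldimethylsilyl)oxy]-5-oxohept-1-yn-1-yl]-5,6-dihydro-2H-pyran-2-one | O=C1C=CC[C@H](C#CCCC(=O)[C@H](C)O[Si](C)(C)C(C)(C)C)O1 | intermediate
12 | (R)-6-[(S,Z)-6-[(tert-butyldimethylsilyl)oxy]-5-oxohept-1-en-1-yl]-5,6-dihydro-2H-pyran-2-one | O=C1C=CC[C@H](/C=C\CCC(=O)[C@H](C)O[Si](C)(C)C(C)(C)C)O1 | intermediate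
13 | (R)-6-[(1S,2S,6S)-6-[(tert-butyldimethylsilyl)oxy]-1,2-dihydroxy-5-oxoheptyl]-5,6-dihydro-2H-pyran-2-one | O=C1C=CC[C@H]([C@@H](O)[C@@H](O)CCC(=O)[C@H](C)O[Si](C)(C)C(C)(C)C)O1 | intermediate
14 | (R)-6-[(4R,5S)-5-[(S)-4-[(tert-butyldimethylsilyl)oxy]-3-oxopentyl]-2-oxido-1,3,2-dioxathiolan-4-yl]-5,6-dihydro-2H-pyran-2-one (mixture at sulfur) | O=C1C=CC[C@H]([C@H]2OS(=O)O[C@H]2CCC(=O)[C@H](C)O[Si](C)(C)C(C)(C)C)O1 | intermediate
15 | (R)-6-[(4R,5S)-5-[(S)-4-[(tert-butyldimethylsilyl)oxy]-3-oxopentyl]-2,2-dioxido-1,3,2-dioxathiolan-4-yl]-5,6-dihydro-2H-pyran-2-one | O=C1C=CC[C@H]([C@H]2OS(=O)(=O)O[C@H]2CCC(=O)[C@H](C)O[Si](C)(C)C(C)(C)C)O1 | intermediate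
16 | lithium (S)-{(1S,2S)-2-[(S)-2-[(tert-butyldimethylsilyl)oxy]propanoyl]cyclopropyl}[(R)-6-oxo-3,6-dihydro-2H-pyran-2-yl]methyl sulfate | CC(C)(C)[Si](C)(C)O[C@@H](C)C(=O)[C@H]1C[C@@H]1[C@H](OS(=O)(=O)[O-])[C@H]1CC=CC(=O)O1.[Li+] | intermediate
17 | (R)-6-[(S)-hydroxy{(1S,2S)-2-[(S)-2-hydroxypropanoyl]cyclopropyl}methyl]-5,6-dihydro-2H-pyran-2-one | C[C@H](O)C(=O)[C@H]1C[C@@H]1[C@H](O)[C@H]1CC=CC(=O)O1 | intermediate
18 | 3-(4-methoxyphenyl)prop-2-ynoic acid | COc1ccc(C#CC(=O)O)cc1 | starting material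
19 | (Z)-3-(4-methoxyphenyl)prop-2-enoic acid | COc1ccc(/C=C\C(=O)O)cc1 | intermediate
20 | brevipolide I, (R)-6-[(S)-hydroxy{(1S,2S)-2-[(S)-2-{[(Z)-3-(4-methoxyphenyl)prop-2-enoyl]oxy}propanoyl]cyclopropyl}methyl]-5,6-dihydro-2H-pyran-2-one | COc1ccc(/C=C\C(=O)O[C@@H](C)C(=O)[C@H]2C[C@@H]2[C@H](O)[C@H]2CC=CC(=O)O2)cc1 | target

**Step count and risks**
Total step count: 10. Longest linear sequence: 9 (steps 1–8 and 10, from 1).

Most likely to fail:

Step 4 (one-pot aldol, Z-olefination, lactonisation). The secondary-amine catalyst can add to the ynal, and the free aldol 9 can dehydrate or undergo retro-aldol before it is olefinated. Fallback, setting out from 6 and coming back at 9: C6 is set by reagent control. Compound 6 is treated with (+)-B-allyldiisopinocampheylborane (Et2O, −78 °C, ethanolamine work-up), which should deliver allyl to the Re face of the aldehyde only and give the homoallylic alcohol (2S,8R)-2-[(tert-butyldimethylsilyl)oxy]-8-hydroxyundec-10-en-6-yn-3-one F1. The reagent enantiomer is chosen from the usual facial rule and should be confirmed on the first run. Lemieux–Johnson cleavage of the terminal olefin of F1 (OsO4 cat., NaIO4, 2,6-lutidine, dioxane–H2O; the alkyne is inert) gives aldol 9, which re-enters step 4 at the olefination.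

Step 8 (key cyclisation). The dihydropyranone can be deprotonated at C5 and ring-open, the cyclic sulfate can undergo E2, and the cyclopropylcarbinyl sulfate 16 may ionise and rearrange during acid methanolysis. Fallback, setting out from 15 and coming back at 17: the true cis-epoxide is used, which resists elimination and releases the C1' alkoxide directly.
- LiBr (THF, rt) opens 15 at the less hindered C2' with inversion to give lithium (1R,2R,6S)-2-bromo-6-[(tert-butyldimethylsilyl)oxy]-5-oxo-1-[(R)-6-oxo-3,6-dihydro-2H-pyran-2-yl]heptyl sulfate F2.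
- Catalytic H2SO4 with 1 equiv H2O in THF hydrolyses it to the bromohydrin (R)-6-[(1R,2R,6S)-2-bromo-6-[(tert-butyldimethylsilyl)oxy]-1-hydroxy-5-oxoheptyl]-5,6-dihydro-2H-pyran-2-one F3.
- Ag2O (CH2Cl2, rt) closes it, with a second inversion at C2', to the cis-epoxide (R)-6-[(2S,3S)-3-[(S)-4-[(tert-butyldimethylsilyl)oxy]-3-oxopentyl]oxiran-2-yl]-5,6-dihydro-2H-pyran-2-one F4.
- LiHMDS (THF, −78 → −20 °C, AcOH quench at low temperature) effects the 3-exo-tet enolate opening of the epoxide to (R)-6-[(S)-{(1S,2S)-2-[(S)-2-[(tert-butyldimethylsilyl)oxy]propanoyl]cyclopropyl}(hydroxy)methyl]-5,6-dihydro-2H-pyran-2-one F5.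
- HCl/MeOH removes the silyl ether and gives 17.

Step 10 (site-selective esterification). Acylation may also occur at C1'–OH, and the Z-cinnamoyl unit may isomerise. Fallback, setting out from 15 and coming back at 20: the sulfate is kept as a temporary protecting group for C1'–O.
- The cyclisation is run as in step 8, but the lithium sulfate 16 is not methanolysed.
- HF·pyridine (THF–pyridine, 0 °C) removes only the silyl ether to give lithium (S)-{(1S,2S)-2-[(S)-2-hydroxypropanoyl]cyclopropyl}[(R)-6-oxo-3,6-dihydro-2H-pyran-2-yl]methyl sulfate F6.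
- Its single free hydroxyl is acylated with 19 (EDC·HCl, DMAP, CH2Cl2–DMF, 0 °C) to the brevipolide I 1'-O-sulfate lithium salt F7.
- Catalytic H2SO4 with 1 equiv H2O in THF (rt) cleaves the sulfate and gives 20.

**Further compounds**
F1 | step 4 | (2S,8R)-2-[(tert-butyldimethylsilyl)oxy]-8-hydroxyundec-10-en-6-yn-3-one | C=CC[C@@H](O)C#CCCC(=O)[C@H](C)O[Si](C)(C)C(C)(C)C
F2 | step 8 | lithium (1R,2R,6S)-2-bromo-6-[(tert-butyldimethylsilyl)oxy]-5-oxo-1-[(R)-6-oxo-3,6-dihydro-2H-pyran-2-yl]heptyl sulfate | O=C1C=CC[C@H]([C@@H](OS(=O)(=O)[O-])[C@H](Br)CCC(=O)[C@H](C)O[Si](C)(C)C(C)(C)C)O1.[Li+]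
F3 | step 8 | (R)-6-[(1R,2R,6S)-2-bromo-6-[(tert-butyldimethylsilyl)oxy]-1-hydroxy-5-oxoheptyl]-5,6-dihydro-2H-pyran-2-one | O=C1C=CC[C@H]([C@@H](O)[C@H](Br)CCC(=O)[C@H](C)O[Si](C)(C)C(C)(C)C)O1
F4 | step 8 | (R)-6-[(2S,3S)-3-[(S)-4-[(tert-butyldimethylsilyl)oxy]-3-oxopentyl]oxiran-2-yl]-5,6-dihydro-2H-pyran-2-one | O=C1C=CC[C@H]([C@H]2O[C@H]2CCC(=O)[C@H](C)O[Si](C)(C)C(C)(C)C)O1
F5 | step 8 | (R)-6-[(S)-{(1S,2S)-2-[(S)-2-[(tert-butyldimethylsilyl)oxy]propanoyl]cyclopropyl}(hydroxy)methyl]-5,6-dihydro-2H-pyran-2-one | CC(C)(C)[Si](C)(C)O[C@@H](C)C(=O)[C@H]1C[C@@H]1[C@H](O)[C@H]1CC=CC(=O)O1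
F6 | step 10 | lithium (S)-{(1S,2S)-2-[(S)-2-hydroxypropanoyl]cyclopropyl}[(R)-6-oxo-3,6-dihydro-2H-pyran-2-yl]methyl sulfate | C[C@H](O)C(=O)[C@H]1C[C@@H]1[C@H](OS(=O)(=O)[O-])[C@H]1CC=CC(=O)O1.[Li+]
F7 | step 10 | brevipolide I 1'-O-sulfate lithium salt | COc1ccc(/C=C\C(=O)O[C@@H](C)C(=O)[C@H]2C[C@@H]2[C@H](OS(=O)(=O)[O-])[C@H]2CC=CC(=O)O2)cc1.[Li+]
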